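## Retrosynthetic overview

1. Target ⇐ oxidative radical cascade (Mn(OAc)3) on the 7-endo-prenyl bicyclo[3.3.1]nonane trione: the C-3 radical closes the seven-membered (homoadamantane) ring, then a 5-exo closure makes the cyclopentane and leaves the isopropenyl group.
2. Bicyclic trione ⇐ ring A stitched onto a 2-benzoylcyclohexanone (ring B) with carbonyldiimidazole; the quaternary C-5 is made first, by acylation and then geranylation anti to prenyl.
3. Ring B ⇐ 1,3 O-to-C shift of a cyclic tertiary-alkyl vinylogous ester ⇐ key disconnection: the C–O bond between the diketone enol oxygen and the isopropenyl carbon (cobalt-hydride hydroalkoxylation).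
4. Acyclic 1,3-diketone ⇐ (S)-limonene (ring ozonolysis, Wittig, Claisen benzoylation); its stereocentre becomes C-7 and steers every later centre.
5. Ring order: oxane (C–O) → ring B → ring A → seven-membered ring → cyclopentane.

Assumption: core atoms carry the usual acylphloroglucinol locants (C-1 benzoyl bridgehead, C-3, C-5 geranyl bridgehead, C-7 prenyl, C-8 gem-dimethyl, C-9 bridging ketone) in the Why lines, and labile 1,3-dicarbonyl CH centres are drawn as the expected major epimer.

## Route

Step 1
Reactants: 1 (S)-(−)-limonene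
Product: 3 (3S)-6-oxo-3-(prop-1-en-2-yl)heptanal, via limonene ozonide 2 (not isolated)
Conditions: O3 (1.0 equiv), CH2Cl2, −78 °C; then Me2S, −78 °C to rt
Reagents that add atoms: ozone, [O-][O+]=O
Why: Criegee ozonolysis, in which the electron-rich trisubstituted ring alkene reacts faster than the 1,1-disubstituted isopropenyl group, so one equivalent of ozone cleaves only the ring and the isopropenyl-bearing stereocentre (future C-7) is untouched.

Step 2
Reactants: 3 (3S)-6-oxo-3-(prop-1-en-2-yl)heptanal; 4 isopropyltriphenylphosphonium iodide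
Product: 6 (5S)-8-methyl-5-(prop-1-en-2-yl)non-7-en-2-one, via phosphorus ylide 5 (not isolated)
Conditions: 4, n-BuLi, THF, 0 °C; then 3, −78 °C to 0 °C
Reagents that add atoms: none
Why: Wittig olefination, in which the non-stabilised ylide adds to the aldehyde far faster than to the methyl ketone and turns CH2CHO into the prenyl group; the stereocentre is β to the aldehyde and cannot epimerise.

Step 3
Reactants: 6 (5S)-8-methyl-5-(prop-1-en-2-yl)non-7-en-2-one; 7 methyl benzoate
Product: 8 (6S)-9-methyl-1-phenyl-6-(prop-1-en-2-yl)dec-8-ene-1,3-dione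
Conditions: NaH (2.5 equiv), THF, 65 °C; then aq. HCl
Reagents that add atoms: none
Why: crossed Claisen condensation of a methyl ketone with a non-enolisable ester, which acylates the methyl carbon and is driven by formation of the sodium 1,3-diketonate; no stereocentre is involved.

Step 4
Reactants: 8 (6S)-9-methyl-1-phenyl-6-(prop-1-en-2-yl)dec-8-ene-1,3-dione
Product: 9 (2Z)-2-[(5S)-6,6-dimethyl-5-(3-methylbut-2-en-1-yl)oxan-2-ylidene]-1-phenylethan-1-one
Conditions: [N,N′-bis(3,5-di-tert-butylsalicylidene)ethylenediaminato]cobalt (C32H46CoN2O2, 3 mol %), N-fluoro-2,4,6-trimethylpyridinium triflate (1.3 equiv), PhSiH3 (1.3 equiv), PhCF3, 0 °C to rt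
Reagents that add atoms: none
Why: Proposed new method: the cobalt hydride transfers a hydrogen atom selectively to the 1,1-disubstituted alkene (not the trisubstituted prenyl), the tertiary radical is captured by cobalt and oxidised to a cationic alkylcobalt (tetravalent cobalt), and this is displaced 6-exo by the hydrogen-bonded enol oxygen to give the tertiary-alkyl vinylogous ester without free acid, so the adjacent stereocentre and the prenyl group stay intact; the closest known reaction type is the cobalt–salen/N-fluoropyridinium/silane Markovnikov hydroalkoxylation of alkenols (radical–polar crossover, related to the Mukaiyama hydration), which has not been shown with a 1,3-diketone enol oxygen as the nucleophile or with this alkene discrimination.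

Step 5
Reactants: 9 (2Z)-2-[(5S)-6,6-dimethyl-5-(3-methylbut-2-en-1-yl)oxan-2-ylidene]-1-phenylethan-1-one
Product: 10 (2R,4S)-2-benzoyl-3,3-dimethyl-4-(3-methylbut-2-en-1-yl)cyclohexan-1-one
Conditions: Me3SiOTf (10 mol %), CH2Cl2, −78 °C to −30 °C
Reagents that add atoms: none
Why: Lewis-acid 1,3 O-to-C shift (Petasis–Ferrier-type ring contraction ending in a Reetz-type tert-alkylation), in which O-silylation and heterolysis of the tertiary C–O bond give a tethered tertiary cation and a silyl dienol ether that recombine at carbon through a six-membered chair, trading C–O for C–C plus C=O; C-7 is retained and C-1 forms as an epimerisable diketone centre.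

Step 6
Reactants: 11 2-methylbut-3-en-2-ol; 12 triethyl orthoacetate
Product: 14 ethyl 5-methylhex-4-enoate, via ketene acetal 13 (not isolated)
Conditions: EtCO2H (cat.), 140 °C, EtOH distilled off
Reagents that add atoms: none
Why: Johnson–Claisen orthoester rearrangement, in which acid-catalysed exchange gives the ketene acetal that undergoes a [3,3]-sigmatropic shift to the γ,δ-unsaturated ester; no stereocentre.

Step 7
Reactants: 10 (2R,4S)-2-benzoyl-3,3-dimethyl-4-(3-methylbut-2-en-1-yl)cyclohexan-1-one; 14 ethyl 5-methylhex-4-enoate; 15 geranyl bromide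
Product: 17 (2S,4R,6R)-2-benzoyl-6-[(2E)-3,7-dimethylocta-2,6-dien-1-yl]-3,3-dimethyl-4-(3-methylbut-2-en-1-yl)-6-(5-methylhex-4-enoyl)cyclohexan-1-one, via triketone 16 (not isolated)
Conditions: LiN(iPr)2 (3.2 equiv), THF, −78 °C to 0 °C; 14, −78 °C to 0 °C; then 15, DMPU, 0 °C to rt; aq. NH4Cl
Reagents that add atoms: none
Why: Hauser–Harris dianion chemistry, in which the γ-carbanion (C-5) of the diketone dianion is acylated by the ester (Claisen) and the resulting triketone enolate is C-alkylated at C-5 by geranyl bromide axially, anti to the equatorial C-7 prenyl group, which sets the quaternary centre with geranyl trans and the acyl chain cis to prenyl; C-1 is shielded by the neighbouring gem-dimethyl group.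

Step 8
Reactants: 17 (2S,4R,6R)-2-benzoyl-6-[(2E)-3,7-dimethylocta-2,6-dien-1-yl]-3,3-dimethyl-4-(3-methylbut-2-en-1-yl)-6-(5-methylhex-4-enoyl)cyclohexan-1-one; 18 1,1′-carbonyldiimidazole
Product: 22 (1R,5R,7R)-1-benzoyl-5-[(2E)-3,7-dimethylocta-2,6-dien-1-yl]-4-hydroxy-8,8-dimethyl-3,7-bis(3-methylbut-2-en-1-yl)bicyclo[3.3.1]non-3-ene-2,9-dione, via acyl imidazole 19 (not isolated), via acylketene 20 (not isolated), via enol lactone 21 (not isolated)
Conditions: LiN(SiMe3)2 (2.2 equiv), THF, −78 °C; 18, −78 °C to rt, then 60 °C; aq. HCl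
Reagents that add atoms: none
Why: Dieckmann-type carbonylative annulation, in which the kinetic side-chain enolate (C-3) is C-acylated by carbonyldiimidazole, loss of imidazole gives an acylketene that is trapped reversibly at the diketone oxygen (enol lactone) and irreversibly at C-1 because the bridged trione leaves the equilibrium as its stable vinylogous-acid enolate; ring A can only close on the face carrying the acyl chain, so the C-1 configuration and the 7-endo prenyl relationship follow from C-5.

Step 9
Reactants: 22 (1R,5R,7R)-1-benzoyl-5-[(2E)-3,7-dimethylocta-2,6-dien-1-yl]-4-hydroxy-8,8-dimethyl-3,7-bis(3-methylbut-2-en-1-yl)bicyclo[3.3.1]non-3-ene-2,9-dione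
Product: 23 target CNP0110731.1
Conditions: Mn(OAc)3·2H2O (2.2 equiv), Cu(OAc)2·H2O (0.3 equiv), AcOH, rt
Reagents that add atoms: none
Why: oxidative radical cyclisation with trivalent manganese (the reaction type used for caged acylphloroglucinols), in which the C-3 radical adds 7-exo to the endo C-7 prenyl group with its CMe2 end turned away from the C-8/benzoyl side, the tertiary radical closes 5-exo onto the C-3 prenyl group from the open face, and divalent copper oxidises the last tertiary radical to the less substituted alkene (isopropenyl); the three new stereocentres are fixed by the cage geometry.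

## Compound list

1 | (S)-(−)-limonene | CC1=CC[C@H](CC1)C(C)=C | starting material
2 | limonene ring ozonide (1,2,4-trioxolane across the former ring C=C, side-chain centre S, acetal carbons as a mixture) | CC12OC(C[C@H](CC1)C(C)=C)OO2 | intermediate
3 | (3S)-6-oxo-3-(prop-1-en-2-yl)heptanal | O=CC[C@H](CCC(C)=O)C(C)=C | intermediate
4 | isopropyltriphenylphosphonium iodide | CC(C)[P+](c1ccccc1)(c1ccccc1)c1ccccc1.[I-] | starting material
5 | (propan-2-ylidene)triphenylphosphorane | CC(C)=P(c1ccccc1)(c1ccccc1)c1ccccc1 | intermediate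
6 | (5S)-8-methyl-5-(prop-1-en-2-yl)non-7-en-2-one | CC(=O)CC[C@@H](CC=C(C)C)C(C)=C | intermediate
7 | methyl benzoate | COC(=O)c1ccccc1 | starting material
8 | (6S)-9-methyl-1-phenyl-6-(prop-1-en-2-yl)dec-8-ene-1,3-dione | O=C(CC(=O)c1ccccc1)CC[C@@H](CC=C(C)C)C(C)=C | intermediate
9 | (2Z)-2-[(5S)-6,6-dimethyl-5-(3-methylbut-2-en-1-yl)oxan-2-ylidene]-1-phenylethan-1-one | O=C(/C=C1/CC[C@@H](CC=C(C)C)C(C)(C)O1)c1ccccc1 | intermediate
10 | (2R,4S)-2-benzoyl-3,3-dimethyl-4-(3-methylbut-2-en-1-yl)cyclohexan-1-one (benzoyl cis to prenyl, C-2 labile) | O=C1CC[C@@H](CC=C(C)C)C(C)(C)[C@H]1C(=O)c1ccccc1 | intermediate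
11 | 2-methylbut-3-en-2-ol | CC(C)(O)C=C | starting material
12 | triethyl orthoacetate | CCOC(C)(OCC)OCC | starting material
13 | 1-ethoxy-1-[(2-methylbut-3-en-2-yl)oxy]ethene | C=C(OCC)OC(C)(C)C=C | intermediate
14 | ethyl 5-methylhex-4-enoate | CCOC(=O)CCC=C(C)C | intermediate
15 | geranyl bromide, (2E)-1-bromo-3,7-dimethylocta-2,6-diene | BrC/C=C(\C)CCC=C(C)C | starting material
16 | (2R,4R,6R)-2-benzoyl-3,3-dimethyl-4-(3-methylbut-2-en-1-yl)-6-(5-methylhex-4-enoyl)cyclohexan-1-one (all-cis, triketo tautomer drawn, C-2 and C-6 labile) | O=C1[C@H](C(=O)c2ccccc2)C(C)(C)[C@H](CC=C(C)C)C[C@@H]1C(=O)CCC=C(C)C | intermediate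
17 | (2S,4R,6R)-2-benzoyl-6-[(2E)-3,7-dimethylocta-2,6-dien-1-yl]-3,3-dimethyl-4-(3-methylbut-2-en-1-yl)-6-(5-methylhex-4-enoyl)cyclohexan-1-one (geranyl trans, acyl chain cis to prenyl) | O=C1[C@H](C(=O)c2ccccc2)C(C)(C)[C@H](CC=C(C)C)C[C@]1(C/C=C(\C)CCC=C(C)C)C(=O)CCC=C(C)C | intermediate
18 | 1,1′-carbonyldiimidazole | O=C(n1ccnc1)n1ccnc1 | starting material
19 | acyl imidazole: 17 with an (imidazol-1-yl)carbonyl group on the α-carbon of the 5-methylhex-4-enoyl chain (ring centres as in 17, new centre as a mixture) | O=C1[C@H](C(=O)c2ccccc2)C(C)(C)[C@H](CC=C(C)C)C[C@]1(C/C=C(\C)CCC=C(C)C)C(=O)C(CC=C(C)C)C(=O)n1ccnc1 | intermediate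
20 | acylketene: 17 with the side-chain α-carbon converted to C(prenyl)=C=O (ring centres as in 17) | O=C1[C@H](C(=O)c2ccccc2)C(C)(C)[C@H](CC=C(C)C)C[C@]1(C/C=C(\C)CCC=C(C)C)C(=O)C(CC=C(C)C)=C=O | intermediate
21 | enol lactone: the C-9 enol oxygen acylated by the new carbonyl, six-membered pyran-2,4-dione fused to ring B (C-5 and C-7 as in 17) | O=C1OC2=C(C(=O)c3ccccc3)C(C)(C)[C@H](CC=C(C)C)C[C@]2(C/C=C(\C)CCC=C(C)C)C(=O)C1CC=C(C)C | intermediate
22 | (1R,5R,7R)-1-benzoyl-5-[(2E)-3,7-dimethylocta-2,6-dien-1-yl]-4-hydroxy-8,8-dimethyl-3,7-bis(3-methylbut-2-en-1-yl)bicyclo[3.3.1]non-3-ene-2,9-dione (7-endo prenyl) | CC(C)=CCC1=C(O)[C@@]2(C/C=C(\C)CCC=C(C)C)C[C@@H](CC=C(C)C)C(C)(C)[C@](C(=O)c3ccccc3)(C2=O)C1=O | intermediate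
23 | target CNP0110731.1 (benzoyl, geranyl, gem-dimethyl homoadamantane trione with fused isopropenylcyclopentane) | C=C(C)[C@@H]1C[C@@]23C(=O)[C@@]4(C/C=C(\C)CCC=C(C)C)C[C@@H](C[C@H]2C1(C)C)C(C)(C)[C@](C(=O)c1ccccc1)(C4=O)C3=O | target

## Step count and risks

Total step count: 9. Longest linear sequence: 8 steps (1 → 3 → 6 → 8 → 9 → 10 → 17 → 22 → 23); step 6 is the side branch.

The step most likely to fail is the ring A annulation of step 8. Each elementary event has precedent, but the final C-acylation creates a quaternary carbon that already bears a benzoyl group and sits next to the gem-dimethyl carbon, and the enol lactone 21 could become a dead end. The fallback replaces acylation by conjugate addition–elimination. It sets out from 17: LiN(SiMe3)2, CS2 and then MeI convert the side-chain ketone into the α-oxoketene dithioacetal F1. Cs2CO3 in DMF lets the diketone carbon C-1 add to the bis(methylthio) carbon and expel methanethiolate, giving the bicyclic 2-methylthio enone F2. Aqueous LiOH in THF hydrolyses the vinylogous thioester and the sequence returns to the route at 22.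

The second is the proposed cobalt cyclo-etherification of step 4. The N-fluoropyridinium oxidant could fluorinate the diketone carbon, the trisubstituted alkene could compete, or the cationic alkylcobalt could be attacked at carbon or eliminate.

The third is the O-to-C shift of step 5. The tethered tertiary cation may lose a proton instead of recombining at carbon, and a hydride shift from C-7 would erode the stereocentre. The fallback avoids the enol ether altogether and sets out from 8: hydrogen-atom-transfer Markovnikov hydrochlorination (Co(BF4)2·6H2O with a salen-type ligand, TsCl, PhSiH3, EtOH) gives the tertiary chloride F3. AgOTf in CH2Cl2 at −40 °C ionises it for direct intramolecular tert-alkylation of the diketone carbon, returning to the route at 10.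

## Further compounds

F1 | step 8 | α-oxoketene dithioacetal: 17 with the side-chain CH2 next to the ketone converted to C(prenyl)=C(SMe)2 (ring centres as in 17) | O=C1[C@H](C(=O)c2ccccc2)C(C)(C)[C@H](CC=C(C)C)C[C@]1(C/C=C(\C)CCC=C(C)C)C(=O)C(CC=C(C)C)=C(SC)SC
F2 | step 8 | 1-benzoyl-5-geranyl-8,8-dimethyl-2-(methylsulfanyl)-3,7-bis(3-methylbut-2-en-1-yl)bicyclo[3.3.1]non-2-ene-4,9-dione (bridgeheads and C-7 as in 22) | CC(C)=CCC1=C(SC)[C@]2(C(=O)c3ccccc3)C(C)(C)[C@H](CC=C(C)C)C[C@](C/C=C(\C)CCC=C(C)C)(C1=O)C2=O
F3 | step 5 | (6S)-6-(2-chloropropan-2-yl)-9-methyl-1-phenyldec-8-ene-1,3-dione | O=C(CC(=O)c1ccccc1)CC[C@@H](CC=C(C)C)C(C)(C)Cl
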